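**Pl**an
1. Numbering (germacrane): C1 furanone C=O, C2 furanone CH, C3 furanone O–C=, C4=C5 ring alkene (C15 = CH2OH on C4), C6 lactone O–CH, C7, C8 (ester carbon), C9 (CH2), C10 (quaternary; C14 = CH3; bridging O-10), C11=C13 methylene, C12 lactone C=O.
2. Retrosynthetic cuts, in order: O15–Si and O8–acyl; C7–C8, which opens the nine-membered ring O10–C3–C4=C5–C6–C7–C8–C9–C10; C7=C11 and O6–C12 (butenolide); O10–C3 (furanone); C1–C2; C3–C4; C5–C6.
3. Enabling feature: C13=C11–C7–C8–O8 is a homoallylic alcohol built into the α-methylene-γ-butyrolactone. It is the retron of a carbonyl allylation by a 3-(metallomethyl)butenolide, and C7–C8 belongs to the nine-membered ring only.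
4. Forward order: the chain is joined at C1–C2, then the furanone ring, then the butenolide ring, and the nine-membered ring last. The helpers (allylic bromide on C13, endocyclic C7=C11) are consumed in the closing event itself.
5. Stereochemistry: C10 comes from (S)-citramalic acid and C6 from a catalytic asymmetric alkynylation. Z-C4=C5 comes from a hydroxyl-directed trans-hydroalumination/iodination. C7 and C8 are set in the ring closure (C6 control, chair array), and C8 is then inverted by the esterification.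

Key step: step 15

Assumption: the (R,R) antipode of the ProPhenol ligand is taken to deliver the (4S)-carbinol of step 4. If the sense of induction is the opposite, the (S,S) ligand is used with no other change.

**Step 1**
Reactants: 1 (S)-citramalic acid
Product: 2 (S)-2-(2,2,4-trimethyl-5-oxo-1,3-dioxolan-4-yl)acetic acid
Conditions: 2,2-dimethoxypropane, p-TsOH·H2O (cat.), CH2Cl2, rt
Reagents that add atoms: 2,2-dimethoxypropane COC(C)(C)OC
Why: Acid-catalysed transacetalisation ties the tertiary hydroxyl and the adjacent carboxyl group into the favoured five-membered dioxolanone, which leaves the distal carboxyl group free and does not touch the chiral-pool C10 centre.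

**Step 2**
Reactants: 2 (S)-2-(2,2,4-trimethyl-5-oxo-1,3-dioxolan-4-yl)acetic acid
Product: 3 (S)-5-(2-hydroxyethyl)-2,2,5-trimethyl-1,3-dioxolan-4-one
Conditions: BH3·THF, THF, 0 °C to rt; then H2O
Reagents that add atoms: none
Why: Chemoselective borane reduction takes the free carboxylic acid through its acyloxyborane much faster than the dioxolanone carbonyl, and the neutral work-up keeps the hydroxyethyl dioxolanone from translactonising.

**Step 3**
Reactants: 3 (S)-5-(2-hydroxyethyl)-2,2,5-trimethyl-1,3-dioxolan-4-one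
Product: 4 (S)-5-[2-(tert-butyldimethylsilyloxy)ethyl]-2,2,5-trimethyl-1,3-dioxolan-4-one
Conditions: TBSCl, imidazole, CH2Cl2, 0 °C
Reagents that add atoms: TBSCl CC(C)(C)[Si](C)(C)Cl
Why: Imidazole-promoted silylation caps the primary alcohol (future C8) at once, so that it can neither attack the dioxolanone nor later compete with O-10 for the ynone.

**Step 4**
Reactants: 5 tert-butyl(prop-2-yn-1-yloxy)diphenylsilane; 6 (E)-crotonaldehyde
Product: 7 (4S,5E)-1-(tert-butyldiphenylsilyloxy)hept-5-en-2-yn-4-ol
Conditions: (R,R)-ProPhenol (10 mol %), Ph3P=O (20 mol %), Me2Zn, toluene, 0–4 °C; aq. NH4Cl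
Reagents that add atoms: none
Why: Zn–ProPhenol-catalysed asymmetric alkynylation, a reaction suited to α,β-unsaturated aldehydes, adds the alkynylzinc to one enal face inside the dinuclear zinc pocket and so sets C6, while the propenyl group is the later metathesis handle.

**Step 5**
Reactants: 7 (4S,5E)-1-(tert-butyldiphenylsilyloxy)hept-5-en-2-yn-4-ol
Product: 9 (2Z,4S,5E)-1-(tert-butyldiphenylsilyloxy)-2-iodohepta-2,5-dien-4-ol, via cyclic alkenylalanate 8 (not isolated)
Conditions: Red-Al, THF, 0 °C to rt; then I2, THF, −78 °C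
Reagents that add atoms: iodine II
Why: Hydroxyl-directed trans-hydroalumination of the propargylic alcohol puts hydride on C5 and aluminium on C4 within a five-membered O–Al–C ring, so iodinolysis with retention gives only the iodide with I cis to C6 (the future Z-C4=C5 geometry), the low temperature suppressing loss of the silyloxy group to an allene.

**Step 6**
Reactants: 9 (2Z,4S,5E)-1-(tert-butyldiphenylsilyloxy)-2-iodohepta-2,5-dien-4-ol
Product: 10 (2Z,4S,5E)-1-(tert-butyldiphenylsilyloxy)-2-iodo-4-(triethylsilyloxy)hepta-2,5-diene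
Conditions: TESCl, imidazole, CH2Cl2, 0 °C
Reagents that add atoms: TESCl CC[Si](Cl)(CC)CC
Why: Silylation masks O-6, which would otherwise quench the acetylide of step 8 and, as a (Z)-enynol, cycloisomerise to a furan under the gold catalysis of step 9.

**Step 7**
Reactants: 10 (2Z,4S,5E)-1-(tert-butyldiphenylsilyloxy)-2-iodo-4-(triethylsilyloxy)hepta-2,5-diene; 11 ethynylmagnesium bromide
Product: 12 (3E,5S,6E)-3-[(tert-butyldiphenylsilyloxy)methyl]-5-(triethylsilyloxy)octa-3,6-dien-1-yne (ethynyl group cis to the carbinol carbon)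
Conditions: 11, ZnBr2, THF, 0 °C; then 10, Pd(PPh3)4 (5 mol %), THF, rt
Reagents that add atoms: none
Why: Negishi coupling of an alkenyl iodide with ethynylzinc bromide proceeds with retention of the alkene geometry and gives the terminal enyne (C2≡C3–C4) directly, without a silyl-alkyne detour.

**Step 8**
Reactants: 12 (3E,5S,6E)-3-[(tert-butyldiphenylsilyloxy)methyl]-5-(triethylsilyloxy)octa-3,6-dien-1-yne; 4 (S)-5-[2-(tert-butyldimethylsilyloxy)ethyl]-2,2,5-trimethyl-1,3-dioxolan-4-one
Product: 15 (3S,7E,9S,10E)-1-(tert-butyldimethylsilyloxy)-7-[(tert-butyldiphenylsilyloxy)methyl]-3-hydroxy-3-methyl-9-(triethylsilyloxy)dodeca-7,10-dien-5-yn-4-one, via lithium acetylide 13 (not isolated), via lithium dioxolanolate adduct 14 (not isolated)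
Conditions: n-BuLi (1.0 equiv), THF, −78 °C; then 4, −78 to −40 °C; aq. NH4Cl
Reagents that add atoms: none
Why: Acylation of a lithium acetylide by the dioxolanone (nucleophilic acyl substitution) should stop at the ketone stage because the tetrahedral alkoxide 14 persists at low temperature and sheds acetone only on quenching, which unveils ketone C1 and free O-10 in one operation without involving either stereocentre.

**Step 9**
Reactants: 15 the γ-hydroxy ynone of step 8
Product: 16 (2S)-2-[2-(tert-butyldimethylsilyloxy)ethyl]-5-[(2Z,4S,5E)-1-(tert-butyldiphenylsilyloxy)-4-(triethylsilyloxy)hepta-2,5-dien-2-yl]-2-methylfuran-3(2H)-one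
Conditions: (4-CF3C6H4)3PAuCl (5 mol %), AgOTf (5 mol %), toluene, rt
Reagents that add atoms: none
Why: Gold(I)-catalysed 5-endo-dig cycloisomerisation of a γ-hydroxy ynone (hydroalkoxylation, then protodeauration) is a known entry to 2,2-disubstituted 3(2H)-furanones, closes the first ring through O10–C3 and leaves C10, C6 and the Z-alkene unchanged.

**Step 10**
Reactants: 16 the bis-silylated furanone of step 9
Product: 17 (2S)-2-[2-(tert-butyldimethylsilyloxy)ethyl]-5-[(2Z,4S,5E)-1-(tert-butyldiphenylsilyloxy)-4-hydroxyhepta-2,5-dien-2-yl]-2-methylfuran-3(2H)-one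
Conditions: HF·pyridine, pyridine, THF, 0 °C
Reagents that add atoms: none
Why: Buffered HF·pyridine cleaves the secondary triethylsilyl ether well before the primary TBS and TBDPS ethers (selective desilylation), and the carbinol is carried on at once because O-6 sits cis to the electrophilic C3 of the furanone.

**Step 11**
Reactants: 17 the C6 carbinol of step 10; 18 2-(bromomethyl)acrylic acid
Product: 20 (2Z,4S,5E)-2-{(5S)-5-[2-(tert-butyldimethylsilyloxy)ethyl]-5-methyl-4-oxo-4,5-dihydrofuran-2-yl}-1-(tert-butyldiphenylsilyloxy)hepta-2,5-dien-4-yl 2-(bromomethyl)acrylate, via acid chloride 19 (not isolated)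
Conditions: 18, (COCl)2, DMF (cat.), CH2Cl2, 0 °C to rt, concentrate; then 17, 2,6-lutidine, CH2Cl2, −20 to 0 °C
Reagents that add atoms: none
Why: Acylation with the preformed acid chloride and a hindered, non-nucleophilic pyridine base (no DMAP, which would displace the allylic bromide) esterifies O-6 with retention and brings in C11, C12, C13 and the bromide needed for the ring closure.

**Step 12**
Reactants: 20 the 2-(bromomethyl)acrylate of step 11
Product: 21 (5R)-3-(bromomethyl)-5-[(1Z)-2-{(5S)-5-[2-(tert-butyldimethylsilyloxy)ethyl]-5-methyl-4-oxo-4,5-dihydrofuran-2-yl}-3-(tert-butyldiphenylsilyloxy)prop-1-en-1-yl]furan-2(5H)-one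
Conditions: Grubbs II (10 mol %), 1,4-benzoquinone (cat.), CH2Cl2 (5 mM), 40 °C
Reagents that add atoms: none
Why: Ring-closing metathesis starts at the propenyl group and closes onto the 1,1-disubstituted acrylate to give the butenolide with loss of propene, as known for methacrylates of secondary allylic alcohols, while the trisubstituted, furanone-conjugated C4=C5 bond is too hindered and electron-poor to take part.

**Step 13**
Reactants: 21 the silylated bromomethyl butenolide of step 12
Product: 22 (5R)-3-(bromomethyl)-5-[(1Z)-3-(tert-butyldiphenylsilyloxy)-2-{(5S)-5-(2-hydroxyethyl)-5-methyl-4-oxo-4,5-dihydrofuran-2-yl}prop-1-en-1-yl]furan-2(5H)-one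
Conditions: aq. HF (48 %), MeCN, 0 °C
Reagents that add atoms: none
Why: Aqueous HF in acetonitrile removes the primary TBS ether but not the TBDPS ether (selective desilylation), and the acidic, amine-free medium spares the allylic bromide and the base-sensitive C6–H of the butenolide.

**Step 14**
Reactants: 22 the primary alcohol of step 13
Product: 23 (5R)-3-(bromomethyl)-5-[(1Z)-3-(tert-butyldiphenylsilyloxy)-2-{(5S)-5-methyl-4-oxo-5-(2-oxoethyl)-4,5-dihydrofuran-2-yl}prop-1-en-1-yl]furan-2(5H)-one
Conditions: Dess–Martin periodinane, CH2Cl2, 0 °C to rt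
Reagents that add atoms: none
Why: Dess–Martin oxidation works without base, which matters because the aldehyde could expel the vinylogous carboxylate O-10 by E1cB elimination (scrambling C10) and the butenolide could enolise at C6.

**Step 15**
Reactants: 23 the bromomethyl butenolide aldehyde of step 14
Product: 25 (6R,7R,8S,10S)-15-(tert-butyldiphenylsilyloxy)-8-hydroxy-1-oxo-3,10-epoxygermacra-2,4Z,11(13)-trien-12,6-olide, via allylchromium(III) species 24 (not isolated)
Conditions: CrCl2 (10 equiv), 4 Å MS, THF, rt, slow addition of 23 (final ca. 1 mM); then H2O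
Reagents that add atoms: none
Why: Two Cr(II) reduce the allylic C13–Br bond to the σ-allylchromium(III) 24, whose Cr binds the C8 aldehyde oxygen while C7 attacks C8 in an SE2′ sense through a six-membered Zimmerman–Traxler array, so that one new bond (C7–C8) closes the nine-membered ring, moves C7=C11 to the exocyclic C11=C13 position and frees O-8. The closest known reaction types are the chromium(II)- or zinc-mediated Barbier-type allylation of aldehydes with 3-(bromomethyl)furan-2(5H)-ones and the intramolecular Nozaki–Hiyama–Kishi allylation used to close ten-membered germacrane carbocycles. The closure is 9-exo-trig at the carbonyl group when counted through O-10 (10-exo-trig through C1–C2), and no other ring is formed. C7 is controlled by C6, because the aldehyde reaches the planar butenolide on the face anti to the C5 alkenyl arm, which gives the trans-fused lactone (7R). C8 is controlled by the chair array, in which the ring-locked allyl unit (C6 trans to CH2Cr) behaves as an E-crotyl metal and C9 sits equatorially, pointing away from the lactone as the tether demands, so the anti adduct (8S) is expected, which is the epimer that step 16 inverts. The step needs γ- over α-attack (inherent to allylchromium reagents), cyclisation over oligomerisation (slow addition, plus the Z-C4=C5 bond and the furanone ring that hold both ends on one side) and allylation over reductive 1,4-loss of the lactone carboxylate (the C6–O bond lies in the butenolide plane, orthogonal to the allyl π system).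

**Step 16**
Reactants: 25 the 8S carbinol of step 15; 26 isovaleric acid
Product: 28 (6R,7R,8R,10S)-15-(tert-butyldiphenylsilyloxy)-8-(3-methylbutanoyloxy)-1-oxo-3,10-epoxygermacra-2,4Z,11(13)-trien-12,6-olide, via alkoxyphosphonium isovalerate 27 (not isolated)
Conditions: PPh3, DIAD, toluene, 0 °C (betaine preformed); then 26, then 25, 0 °C to rt
Reagents that add atoms: none
Why: Mitsunobu esterification activates O-8 as the alkoxyphosphonium ion and isovalerate displaces it by SN2 with inversion (8S to 8R), the betaine being preformed so that free PPh3 does not add to the α-methylene lactone and E2 loss toward C7 being disfavoured because C8–O is antiperiplanar to C7–C6 and not to H-7.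

**Step 17**
Reactants: 28 the silylated ester of step 16
Product: 29 CNP0171896.1, (6R,7R,8R,10S)-15-hydroxy-8-(3-methylbutanoyloxy)-1-oxo-3,10-epoxygermacra-2,4Z,11(13)-trien-12,6-olide
Conditions: HF·pyridine, THF, 0 °C to rt
Reagents that add atoms: none
Why: Fluoride-driven desilylation frees the primary allylic alcohol under mildly acidic conditions that the α-methylene lactone, the isovalerate and the furanone tolerate, and no stereocentre is touched.

**Compound list**
1 | (S)-citramalic acid | C[C@](O)(CC(=O)O)C(=O)O | starting material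
2 | (S)-2-(2,2,4-trimethyl-5-oxo-1,3-dioxolan-4-yl)acetic acid | C[C@@]1(CC(=O)O)OC(C)(C)OC1=O | intermediate
3 | (S)-5-(2-hydroxyethyl)-2,2,5-trimethyl-1,3-dioxolan-4-one | C[C@@]1(CCO)OC(C)(C)OC1=O | intermediate
4 | (S)-5-[2-(tert-butyldimethylsilyloxy)ethyl]-2,2,5-trimethyl-1,3-dioxolan-4-one | C[C@@]1(CCO[Si](C)(C)C(C)(C)C)OC(C)(C)OC1=O | intermediate
5 | tert-butyl(prop-2-yn-1-yloxy)diphenylsilane | C#CCO[Si](c1ccccc1)(c1ccccc1)C(C)(C)C | starting material
6 | (E)-crotonaldehyde | C/C=C/C=O | starting material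
7 | (4S,5E)-1-(tert-butyldiphenylsilyloxy)hept-5-en-2-yn-4-ol | C/C=C/[C@H](O)C#CCO[Si](c1ccccc1)(c1ccccc1)C(C)(C)C | intermediate
8 | sodium cyclic alkenylalanate (O6–Al–C4 five-membered ring, two 2-methoxyethoxy ligands) | [Na+].C/C=C/[C@H]1C=C(CO[Si](c2ccccc2)(c2ccccc2)C(C)(C)C)[Al-](OCCOC)(OCCOC)O1 | intermediate
9 | (2Z,4S,5E)-1-(tert-butyldiphenylsilyloxy)-2-iodohepta-2,5-dien-4-ol | C/C=C/[C@H](O)/C=C(/CO[Si](c1ccccc1)(c1ccccc1)C(C)(C)C)I | intermediate
10 | (2Z,4S,5E)-1-(tert-butyldiphenylsilyloxy)-2-iodo-4-(triethylsilyloxy)hepta-2,5-diene | C/C=C/[C@H](O[Si](CC)(CC)CC)/C=C(/CO[Si](c1ccccc1)(c1ccccc1)C(C)(C)C)I | intermediate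
11 | ethynylmagnesium bromide | C#C[Mg]Br | starting material
12 | (3E,5S,6E)-3-[(tert-butyldiphenylsilyloxy)methyl]-5-(triethylsilyloxy)octa-3,6-dien-1-yne | C/C=C/[C@H](O[Si](CC)(CC)CC)/C=C(/CO[Si](c1ccccc1)(c1ccccc1)C(C)(C)C)C#C | intermediate
13 | lithium acetylide of 12 | C/C=C/[C@H](O[Si](CC)(CC)CC)/C=C(/CO[Si](c1ccccc1)(c1ccccc1)C(C)(C)C)C#C[Li] | intermediate
14 | lithium 4-alkynyl-1,3-dioxolan-4-olate adduct of 13 and 4 (hemiketal carbon undefined) | C/C=C/[C@H](O[Si](CC)(CC)CC)/C=C(/CO[Si](c1ccccc1)(c1ccccc1)C(C)(C)C)C#CC1(O[Li])OC(C)(C)O[C@@]1(C)CCO[Si](C)(C)C(C)(C)C | intermediate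
15 | (3S,7E,9S,10E)-1-(tert-butyldimethylsilyloxy)-7-[(tert-butyldiphenylsilyloxy)methyl]-3-hydroxy-3-methyl-9-(triethylsilyloxy)dodeca-7,10-dien-5-yn-4-one | C/C=C/[C@H](O[Si](CC)(CC)CC)/C=C(/CO[Si](c1ccccc1)(c1ccccc1)C(C)(C)C)C#CC(=O)[C@@](C)(O)CCO[Si](C)(C)C(C)(C)C | intermediate
16 | (2S)-2-[2-(tert-butyldimethylsilyloxy)ethyl]-5-[(2Z,4S,5E)-1-(tert-butyldiphenylsilyloxy)-4-(triethylsilyloxy)hepta-2,5-dien-2-yl]-2-methylfuran-3(2H)-one | C/C=C/[C@H](O[Si](CC)(CC)CC)/C=C(/CO[Si](c1ccccc1)(c1ccccc1)C(C)(C)C)C1=CC(=O)[C@](C)(CCO[Si](C)(C)C(C)(C)C)O1 | intermediate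
17 | (2S)-2-[2-(tert-butyldimethylsilyloxy)ethyl]-5-[(2Z,4S,5E)-1-(tert-butyldiphenylsilyloxy)-4-hydroxyhepta-2,5-dien-2-yl]-2-methylfuran-3(2H)-one | C/C=C/[C@H](O)/C=C(/CO[Si](c1ccccc1)(c1ccccc1)C(C)(C)C)C1=CC(=O)[C@](C)(CCO[Si](C)(C)C(C)(C)C)O1 | intermediate
18 | 2-(bromomethyl)acrylic acid | C=C(CBr)C(=O)O | starting material
19 | 2-(bromomethyl)acryloyl chloride | C=C(CBr)C(=O)Cl | intermediate
20 | (2Z,4S,5E)-2-{(5S)-5-[2-(tert-butyldimethylsilyloxy)ethyl]-5-methyl-4-oxo-4,5-dihydrofuran-2-yl}-1-(tert-butyldiphenylsilyloxy)hepta-2,5-dien-4-yl 2-(bromomethyl)acrylate | C/C=C/[C@H](OC(=O)C(=C)CBr)/C=C(/CO[Si](c1ccccc1)(c1ccccc1)C(C)(C)C)C1=CC(=O)[C@](C)(CCO[Si](C)(C)C(C)(C)C)O1 | intermediate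
21 | (5R)-3-(bromomethyl)-5-[(1Z)-2-{(5S)-5-[2-(tert-butyldimethylsilyloxy)ethyl]-5-methyl-4-oxo-4,5-dihydrofuran-2-yl}-3-(tert-butyldiphenylsilyloxy)prop-1-en-1-yl]furan-2(5H)-one | BrCC1=C[C@H](OC1=O)/C=C(/CO[Si](c2ccccc2)(c2ccccc2)C(C)(C)C)C2=CC(=O)[C@](C)(CCO[Si](C)(C)C(C)(C)C)O2 | intermediate
22 | (5R)-3-(bromomethyl)-5-[(1Z)-3-(tert-butyldiphenylsilyloxy)-2-{(5S)-5-(2-hydroxyethyl)-5-methyl-4-oxo-4,5-dihydrofuran-2-yl}prop-1-en-1-yl]furan-2(5H)-one | BrCC1=C[C@H](OC1=O)/C=C(/CO[Si](c2ccccc2)(c2ccccc2)C(C)(C)C)C2=CC(=O)[C@](C)(CCO)O2 | intermediate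
23 | (5R)-3-(bromomethyl)-5-[(1Z)-3-(tert-butyldiphenylsilyloxy)-2-{(5S)-5-methyl-4-oxo-5-(2-oxoethyl)-4,5-dihydrofuran-2-yl}prop-1-en-1-yl]furan-2(5H)-one | BrCC1=C[C@H](OC1=O)/C=C(/CO[Si](c2ccccc2)(c2ccccc2)C(C)(C)C)C2=CC(=O)[C@](C)(CC=O)O2 | intermediate
24 | allylchromium(III) dichloride derived from 23 (Cr on C13) | Cl[Cr](Cl)CC1=C[C@H](OC1=O)/C=C(/CO[Si](c2ccccc2)(c2ccccc2)C(C)(C)C)C2=CC(=O)[C@](C)(CC=O)O2 | intermediate
25 | (6R,7R,8S,10S)-15-(tert-butyldiphenylsilyloxy)-8-hydroxy-1-oxo-3,10-epoxygermacra-2,4Z,11(13)-trien-12,6-olide | C=C1C(=O)O[C@@H]2/C=C(/CO[Si](c3ccccc3)(c3ccccc3)C(C)(C)C)C3=CC(=O)[C@](C)(C[C@H](O)[C@@H]12)O3 | intermediate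
26 | isovaleric acid | CC(C)CC(=O)O | starting material
27 | C8 alkoxytriphenylphosphonium isovalerate of 25 | C=C1C(=O)O[C@@H]2/C=C(/CO[Si](c3ccccc3)(c3ccccc3)C(C)(C)C)C3=CC(=O)[C@](C)(C[C@H](O[P+](c4ccccc4)(c4ccccc4)c4ccccc4)[C@@H]12)O3.CC(C)CC(=O)[O-] | intermediate
28 | (6R,7R,8R,10S)-15-(tert-butyldiphenylsilyloxy)-8-(3-methylbutanoyloxy)-1-oxo-3,10-epoxygermacra-2,4Z,11(13)-trien-12,6-olide | C=C1C(=O)O[C@@H]2/C=C(/CO[Si](c3ccccc3)(c3ccccc3)C(C)(C)C)C3=CC(=O)[C@](C)(C[C@@H](OC(=O)CC(C)C)[C@@H]12)O3 | intermediate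
29 | CNP0171896.1 | C=C1C(=O)O[C@@H]2/C=C(/CO)C3=CC(=O)[C@](C)(C[C@@H](OC(=O)CC(C)C)[C@@H]12)O3 | target

**Counts**
- Total step count: 17.
- Longest linear sequence: 14 (steps 4–17). Steps 1–3 form the second branch, which joins at step 8.

**Steps most likely to fail**

1. **Step 15.**
 - What may go wrong: the strained, bridged nine-membered transition state may lose to oligomerisation or to simple protonation of the allylchromium. The aldehyde may reach the butenolide face syn to C5. The new chromium alkoxide on O-8 may take over the lactone acyl group from O-6.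
 - Fallback (sets out from 15, comes back at 25): the ten-membered carbocycle is closed before the oxygen bridge exists and is then stitched transannularly.
 - Selective cleavage of the triethylsilyl ether of 15 (HF·pyridine, pyridine) would give the C6 carbinol ynone F1, and acylation with 19 and 2,6-lutidine the bromomethylacrylate ynone F2.
 - Ring-closing metathesis would then give the butenolide ynone F3, aqueous HF the primary alcohol F4, and Dess–Martin oxidation the aldehyde F5.
 - CrCl2 at high dilution (or indium, should Cr(II) reduce the ynone) would form C7–C8 and give the cyclodecenynone carbinol F6, a ring that lacks the bridge strain.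
 - Gold(I)-catalysed transannular 5-endo-dig addition of O-10 to C3, under the conditions of step 9, then leads to 25.
 - This order also keeps a free O-6 away from the furanone. Premature furanone closure at any stage merely returns material to the main line.

2. **Step 16.**
 - What may go wrong: SN2 attack at the hindered C8, flanked by C7 and the neopentyl-type C9, may be slower than elimination. It may also be slower than acyl transfer to the hydrazide, or than an acyloxyphosphonium pathway with retention.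
 - Fallback (sets out from 25, comes back at 28): the configuration is corrected by redox chemistry instead of substitution.
 - Dess–Martin oxidation would give the 8-ketone F7.
 - Luche reduction (NaBH4, CeCl3, MeOH, −78 °C), with hydride delivered from the periphery of the medium ring, would give the 8R carbinol F8.
 - Isovaleric anhydride with catalytic DMAP would then acylate with retention to 28.
 - The same acylation serves if step 15 should deliver the 8R carbinol directly.

3. **Step 8.**
 - What may go wrong: premature collapse of the tetrahedral adduct would allow a second acetylide addition. Attack at the carbonyl group next to the quaternary C10 may also be sluggish.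
 - Fallback (sets out from 4, comes back at 15): the acyl donor is changed to a chelating amide.
 - Aminolysis of 4 with MeNH(OMe)·HCl and i-PrMgCl would give the α-hydroxy Weinreb amide F9.
 - Its magnesium alkoxide (one further equivalent of i-PrMgCl) is treated with acetylide 13, and the chelated adduct releases 15 on quenching.

**Further compounds**
F1 | step 15 | (3S,7E,9S,10E)-1-(tert-butyldimethylsilyloxy)-7-[(tert-butyldiphenylsilyloxy)methyl]-3,9-dihydroxy-3-methyldodeca-7,10-dien-5-yn-4-one | C/C=C/[C@H](O)/C=C(/CO[Si](c1ccccc1)(c1ccccc1)C(C)(C)C)C#CC(=O)[C@@](C)(O)CCO[Si](C)(C)C(C)(C)C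
F2 | step 15 | 2-(bromomethyl)acrylate of F1 at O-6 | C/C=C/[C@H](OC(=O)C(=C)CBr)/C=C(/CO[Si](c1ccccc1)(c1ccccc1)C(C)(C)C)C#CC(=O)[C@@](C)(O)CCO[Si](C)(C)C(C)(C)C
F3 | step 15 | (5R)-3-(bromomethyl)butenolide bearing the (E)-enynone chain with free O-10 and O8-TBS | BrCC1=C[C@H](OC1=O)/C=C(/CO[Si](c2ccccc2)(c2ccccc2)C(C)(C)C)C#CC(=O)[C@@](C)(O)CCO[Si](C)(C)C(C)(C)C
F4 | step 15 | primary alcohol from F3 | BrCC1=C[C@H](OC1=O)/C=C(/CO[Si](c2ccccc2)(c2ccccc2)C(C)(C)C)C#CC(=O)[C@@](C)(O)CCO
F5 | step 15 | C8 aldehyde from F4 | BrCC1=C[C@H](OC1=O)/C=C(/CO[Si](c2ccccc2)(c2ccccc2)C(C)(C)C)C#CC(=O)[C@@](C)(O)CC=O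
F6 | step 15 | (6R,7R,8S,10S)-15-(tert-butyldiphenylsilyloxy)-8,10-dihydroxy-1-oxogermacra-4E,11(13)-dien-2-yn-12,6-olide | C=C1C(=O)O[C@@H]2/C=C(/CO[Si](c3ccccc3)(c3ccccc3)C(C)(C)C)C#CC(=O)[C@@](C)(O)C[C@H](O)[C@@H]12
F7 | step 16 | (6R,7S,10S)-15-(tert-butyldiphenylsilyloxy)-1,8-dioxo-3,10-epoxygermacra-2,4Z,11(13)-trien-12,6-olide | C=C1C(=O)O[C@@H]2/C=C(/CO[Si](c3ccccc3)(c3ccccc3)C(C)(C)C)C3=CC(=O)[C@](C)(CC(=O)[C@@H]12)O3
F8 | step 16 | (6R,7R,8R,10S)-15-(tert-butyldiphenylsilyloxy)-8-hydroxy-1-oxo-3,10-epoxygermacra-2,4Z,11(13)-trien-12,6-olide | C=C1C(=O)O[C@@H]2/C=C(/CO[Si](c3ccccc3)(c3ccccc3)C(C)(C)C)C3=CC(=O)[C@](C)(C[C@@H](O)[C@@H]12)O3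
F9 | step 8 | (S)-4-(tert-butyldimethylsilyloxy)-2-hydroxy-N-methoxy-N,2-dimethylbutanamide | CON(C)C(=O)[C@@](C)(O)CCO[Si](C)(C)C(C)(C)C
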